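The central benzene ring is treated as the middle ring of a 6H-benzo[c]chromen-6-one: its C1 (which carries the methide carbon) and C2 (which carries the resorcinol ring, whose ortho hydroxyl is the lactone oxygen) are the 3,4-bond of a coumarin. A 2-pyrone fused to that bond reacts with the unshielded triple bond of a monosilylated diyne; one [4+2] cycloaddition and loss of CO2 form C4–C5 and C6–C1, close the ring and deliver H at C3 and C4, CH2O at C5 and the ethynyl group at C6. The diene precursor is 8-(methoxymethoxy)pyrano[3,4-c]chromene-4,5-dione; two aryllithium additions later open the lactone to the triaryl carbinol.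

Key step: step 7

Remark: the target has no stereocentre; it is the open ring-chain tautomer of a 6,6-diaryl-6H-benzo[c]chromene, and it is assumed that the quinone methide is the form that persists after neutral work-up, as the target structure implies.
Remark: all four phenols travel as MOM ethers and the benzylic alcohol as a TBS ether, so that one protic-acid step unmasks everything and dehydrates the carbinol; aryl methyl ethers would call for BBr3, which would also attack the benzylic C–O bond.

Step 1
Reactants: 1 2',4'-dihydroxyacetophenone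
Product: 2 1-[2-hydroxy-4-(methoxymethoxy)phenyl]ethan-1-one
Conditions: MOMCl (1.1 equiv), K2CO3, acetone, 0 °C to rt
Reagents that add atoms: chloromethyl methyl ether, COCCl
Why: Williamson-type O-alkylation should occur only at the 4-hydroxyl, because the 2-hydroxyl is held in a hydrogen bond to the ketone and is far less nucleophilic.

Step 2
Reactants: 2 1-[2-hydroxy-4-(methoxymethoxy)phenyl]ethan-1-one; 3 diethyl malonate
Product: 5 ethyl 7-(methoxymethoxy)-4-methyl-2-oxo-2H-chromene-3-carboxylate, via aryl ethyl malonate 4 (not isolated)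
Conditions: 3 (3 equiv), piperidine (0.3 equiv), AcOH (0.1 equiv), neat, 120 °C, EtOH and H2O distilled off
Reagents that add atoms: none
Why: Knoevenagel condensation with lactonisation (coumarin synthesis): acyl transfer to the phenol gives mixed malonate 4, whose active methylene then condenses intramolecularly with the aryl ketone, which offsets the low reactivity of a ketone in this condensation.

Step 3
Reactants: 5 ethyl 7-(methoxymethoxy)-4-methyl-2-oxo-2H-chromene-3-carboxylate
Product: 6 ethyl 4-[(E)-2-(dimethylamino)ethenyl]-7-(methoxymethoxy)-2-oxo-2H-chromene-3-carboxylate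
Conditions: DMF-DMA (2.5 equiv), DMF, 90 °C
Reagents that add atoms: N,N-dimethylformamide dimethyl acetal, COC(OC)N(C)C
Why: Enamine formation of the Leimgruber–Batcho type: the 4-methyl group is vinylogously acidified by the ester and the lactone carbonyl and condenses with the amide acetal to the push–pull enamine, which should adopt the less hindered E geometry.

Step 4
Reactants: 6 ethyl 4-[(E)-2-(dimethylamino)ethenyl]-7-(methoxymethoxy)-2-oxo-2H-chromene-3-carboxylate
Product: 8 8-(methoxymethoxy)pyrano[3,4-c]chromene-4,5-dione, via aldehyde 7 (not isolated)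
Conditions: AcOH/H2O (4:1), 60 °C
Reagents that add atoms: water, O
Why: Acid hydrolysis of the vinylogous amide gives enolisable aldehyde 7, whose enol oxygen acylates on the neighbouring ethyl ester (6-exo-trig lactonisation, as in isocoumarin synthesis from enamino benzoates), and aqueous acetic acid is weak enough to spare the aryl MOM ether.

Step 5
Reactants: 9 1,4-bis(trimethylsilyl)buta-1,3-diyne
Product: 11 5-(trimethylsilyl)penta-2,4-diyn-1-ol, via lithium diynide 10 (not isolated)
Conditions: MeLi·LiBr (1.0 equiv), THF, 0 °C to rt; (CH2O)n, 0 °C to rt; H2O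
Reagents that add atoms: paraformaldehyde (formaldehyde unit), C=O
Why: Selective mono-desilylation by methyllithium (attack at silicon, loss of Me4Si) gives the lithium diynide, which adds to formaldehyde in a standard acetylide 1,2-addition.

Step 6
Reactants: 11 5-(trimethylsilyl)penta-2,4-diyn-1-ol
Product: 12 tert-butyldimethyl{[5-(trimethylsilyl)penta-2,4-diyn-1-yl]oxy}silane
Conditions: TBSCl, imidazole, CH2Cl2, 0 °C to rt
Reagents that add atoms: tert-butyldimethylsilyl chloride, CC(C)(C)[Si](C)(C)Cl
Why: Standard imidazole-promoted silylation of a primary alcohol, which also removes the free hydroxyl that could add to the electrophilic pyrone.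

Step 7
Reactants: 8 8-(methoxymethoxy)pyrano[3,4-c]chromene-4,5-dione; 12 tert-butyldimethyl{[5-(trimethylsilyl)penta-2,4-diyn-1-yl]oxy}silane
Product: 14 8-{[(tert-butyldimethylsilyl)oxy]methyl}-3-(methoxymethoxy)-7-[(trimethylsilyl)ethynyl]-6H-benzo[c]chromen-6-one, via bridged lactone 13 (not isolated)
Conditions: 12 (3 equiv), mesitylene, 170 °C, sealed tube, Ar
Reagents that add atoms: none
Why: The 2-pyrone ring of 8 (diene C4a=C10b–C1=C2) should undergo a concerted, asynchronous inverse-electron-demand Diels–Alder reaction with the CH2OTBS-substituted triple bond of 12 to give the CO2-bridged bicyclic lactone 13, which aromatises at once by retro-[4+2] loss of CO2. The closest known reaction type is the cycloaddition–decarboxylation of 3-acyl and 3-alkoxycarbonyl 2-pyrones with alkynes to give benzoates. The central benzene ring is closed intermolecularly as a six-membered carbocycle by a 4C + 2C cycloaddition that forms both new bonds (C4–C5 and C6–C1 of the target ring) in one event, not by an exo or endo cyclisation. No stereocentre is created in 14, since the two bridgehead centres of racemic 13 are erased when CO2 leaves. The step needs site selectivity, secured by the Me3Si cap that shields the distal triple bond, and regioselectivity, secured because the electrophilic O-bearing CH (C2 of 8) bonds to the alkyne carbon that carries CH2OTBS, the charge that builds on the neighbouring carbon being delocalised into the second triple bond, while the slim alkynyl-bearing carbon is the one that can reach the quaternary C4a. The pyrone is doubly activated by the coumarin lactone (3-acyl pattern), so the reaction should proceed at a temperature that the silyl and MOM ethers tolerate.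

Step 8
Reactants: 14 8-{[(tert-butyldimethylsilyl)oxy]methyl}-3-(methoxymethoxy)-7-[(trimethylsilyl)ethynyl]-6H-benzo[c]chromen-6-one; 15 1-iodo-4-(methoxymethoxy)benzene
Product: 17 8-{[(tert-butyldimethylsilyl)oxy]methyl}-3-(methoxymethoxy)-7-{[4-(methoxymethoxy)phenyl]ethynyl}-6H-benzo[c]chromen-6-one, via terminal alkyne 16 (not isolated)
Conditions: PdCl2(PPh3)2 (5 mol%), CuI (10 mol%), DBU (6 equiv), H2O (1 equiv), MeCN, degassed, rt to 60 °C
Reagents that add atoms: none
Why: One-pot desilylative Sonogashira coupling: DBU and water cleave the C(sp)–SiMe3 bond and the terminal alkyne 16 is coupled at once with the aryl iodide by zerovalent palladium and CuI, at an alkyne terminus remote from the crowded arene, while the TBS ether, the MOM ethers and the lactone tolerate the amidine base.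

Step 9
Reactants: 17 8-{[(tert-butyldimethylsilyl)oxy]methyl}-3-(methoxymethoxy)-7-{[4-(methoxymethoxy)phenyl]ethynyl}-6H-benzo[c]chromen-6-one; 18 1-bromo-4-(methoxymethoxy)benzene
Product: 21 [3-{[(tert-butyldimethylsilyl)oxy]methyl}-6-[2-hydroxy-4-(methoxymethoxy)phenyl]-2-{[4-(methoxymethoxy)phenyl]ethynyl}phenyl]bis[4-(methoxymethoxy)phenyl]methanol, via aryllithium 19 (not isolated), via ring-opened ketone 20 (not isolated)
Conditions: 18 (4.2 equiv), n-BuLi (4.0 equiv), THF, −78 °C; then 17, −78 to 0 °C; H2O; chromatography on Et3N-deactivated silica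
Reagents that add atoms: none
Why: Bromine–lithium exchange gives 19, whose first 1,2-addition to the lactone carbonyl opens the ring to the lithium phenoxide of ketone 20 and whose second addition gives the triaryl carbinol, the usual outcome for a benzo[c]chromenone with excess aryllithium, helped here by the slim ethynyl group as one of the two ortho substituents.

Step 10
Reactants: 21 [3-{[(tert-butyldimethylsilyl)oxy]methyl}-6-[2-hydroxy-4-(methoxymethoxy)phenyl]-2-{[4-(methoxymethoxy)phenyl]ethynyl}phenyl]bis[4-(methoxymethoxy)phenyl]methanol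
Product: 23 Selaginellin F, via deprotected carbinol 22 (not isolated)
Conditions: 3 M aq. HCl, THF/MeOH (1:1), 40 °C
Reagents that add atoms: none
Why: Acid-catalysed acetal hydrolysis and silyl ether cleavage should remove the four MOM groups and the TBS group, and the same acid ionises carbinol 22, which is stabilised by two para-hydroxyphenyl groups and loses water to the fuchsone-type quinone methide (acid-catalysed dehydration), while methanol traps the released formaldehyde and no Lewis acid or halide source threatens the benzylic alcohol.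

Compound list
1 | 2',4'-dihydroxyacetophenone | CC(=O)c1ccc(O)cc1O | starting material
2 | 1-[2-hydroxy-4-(methoxymethoxy)phenyl]ethan-1-one | CC(=O)c1ccc(OCOC)cc1O | intermediate
3 | diethyl malonate | CCOC(=O)CC(=O)OCC | starting material
4 | 2-acetyl-5-(methoxymethoxy)phenyl ethyl malonate | CCOC(=O)CC(=O)Oc1cc(OCOC)ccc1C(C)=O | intermediate
5 | ethyl 7-(methoxymethoxy)-4-methyl-2-oxo-2H-chromene-3-carboxylate | CCOC(=O)C1=C(C)c2ccc(OCOC)cc2OC1=O | intermediate
6 | ethyl 4-[(E)-2-(dimethylamino)ethenyl]-7-(methoxymethoxy)-2-oxo-2H-chromene-3-carboxylate | CCOC(=O)C1=C(/C=C/N(C)C)c2ccc(OCOC)cc2OC1=O | intermediate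
7 | ethyl 7-(methoxymethoxy)-2-oxo-4-(2-oxoethyl)-2H-chromene-3-carboxylate | CCOC(=O)C1=C(CC=O)c2ccc(OCOC)cc2OC1=O | intermediate
8 | 8-(methoxymethoxy)pyrano[3,4-c]chromene-4,5-dione | COCOc1ccc2c(c1)OC(=O)C1=C2C=COC1=O | intermediate
9 | 1,4-bis(trimethylsilyl)buta-1,3-diyne | C[Si](C)(C)C#CC#C[Si](C)(C)C | starting material
10 | [4-(trimethylsilyl)buta-1,3-diyn-1-yl]lithium | [Li]C#CC#C[Si](C)(C)C | intermediate
11 | 5-(trimethylsilyl)penta-2,4-diyn-1-ol | C[Si](C)(C)C#CC#CCO | intermediate
12 | tert-butyldimethyl{[5-(trimethylsilyl)penta-2,4-diyn-1-yl]oxy}silane | C[Si](C)(C)C#CC#CCO[Si](C)(C)C(C)(C)C | intermediate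
13 | CO2-bridged cycloadduct of 8 and 12 (2-oxabicyclo[2.2.2]octa-5,7-dien-3-one core; racemic, bridgehead configuration fixed by the bicycle) | COCOc1ccc2c(c1)OC(=O)C13C(=O)OC(C=C23)C(CO[Si](C)(C)C(C)(C)C)=C1C#C[Si](C)(C)C | intermediate
14 | 8-{[(tert-butyldimethylsilyl)oxy]methyl}-3-(methoxymethoxy)-7-[(trimethylsilyl)ethynyl]-6H-benzo[c]chromen-6-one | COCOc1ccc2c(c1)OC(=O)c1c2ccc(CO[Si](C)(C)C(C)(C)C)c1C#C[Si](C)(C)C | intermediate
15 | 1-iodo-4-(methoxymethoxy)benzene | COCOc1ccc(I)cc1 | starting material
16 | 8-{[(tert-butyldimethylsilyl)oxy]methyl}-7-ethynyl-3-(methoxymethoxy)-6H-benzo[c]chromen-6-one | COCOc1ccc2c(c1)OC(=O)c1c2ccc(CO[Si](C)(C)C(C)(C)C)c1C#C | intermediate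
17 | 8-{[(tert-butyldimethylsilyl)oxy]methyl}-3-(methoxymethoxy)-7-{[4-(methoxymethoxy)phenyl]ethynyl}-6H-benzo[c]chromen-6-one | COCOc1ccc2c(c1)OC(=O)c1c2ccc(CO[Si](C)(C)C(C)(C)C)c1C#Cc1ccc(OCOC)cc1 | intermediate
18 | 1-bromo-4-(methoxymethoxy)benzene | COCOc1ccc(Br)cc1 | starting material
19 | [4-(methoxymethoxy)phenyl]lithium | [Li]c1ccc(OCOC)cc1 | intermediate
20 | [3-{[(tert-butyldimethylsilyl)oxy]methyl}-6-[2-hydroxy-4-(methoxymethoxy)phenyl]-2-{[4-(methoxymethoxy)phenyl]ethynyl}phenyl][4-(methoxymethoxy)phenyl]methanone (lithium phenoxide in the flask) | COCOc1ccc(cc1)C(=O)c1c(-c2ccc(OCOC)cc2O)ccc(CO[Si](C)(C)C(C)(C)C)c1C#Cc1ccc(OCOC)cc1 | intermediate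
21 | [3-{[(tert-butyldimethylsilyl)oxy]methyl}-6-[2-hydroxy-4-(methoxymethoxy)phenyl]-2-{[4-(methoxymethoxy)phenyl]ethynyl}phenyl]bis[4-(methoxymethoxy)phenyl]methanol | COCOc1ccc(cc1)C(O)(c1ccc(OCOC)cc1)c1c(-c2ccc(OCOC)cc2O)ccc(CO[Si](C)(C)C(C)(C)C)c1C#Cc1ccc(OCOC)cc1 | intermediate
22 | [6-(2,4-dihydroxyphenyl)-3-(hydroxymethyl)-2-[(4-hydroxyphenyl)ethynyl]phenyl]bis(4-hydroxyphenyl)methanol | OCc1ccc(-c2ccc(O)cc2O)c(C(O)(c2ccc(O)cc2)c2ccc(O)cc2)c1C#Cc1ccc(O)cc1 | intermediate
23 | Selaginellin F, 4-{[6-(2,4-dihydroxyphenyl)-3-(hydroxymethyl)-2-[(4-hydroxyphenyl)ethynyl]phenyl](4-hydroxyphenyl)methylidene}cyclohexa-2,5-dien-1-one | O=C1C=CC(=C(c2ccc(O)cc2)c2c(-c3ccc(O)cc3O)ccc(CO)c2C#Cc2ccc(O)cc2)C=C1 | target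

Total step count: 10 steps.
Longest linear sequence: 8 steps (1 → 2 → 5 → 6 → 8 → 14 → 17 → 21 → 23); the diyne branch (9 → 11 → 12) has 2 steps.

Steps most likely to fail

Step 7. The unactivated diyne may react too slowly with the electron-poor pyrone, so that thermal decomposition or diyne oligomerisation outruns the cycloaddition. The bond-forming sense may also leak, with the CH2OTBS-bearing carbon bonding to the quaternary C4a. The fallback sets out from 8 and comes back at 14; it replaces the alkyne by an electron-rich enol ether whose oxygen dictates the regiochemistry. Commercial 3-[(tert-butyldimethylsilyl)oxy]propanal and lithium (trimethylsilyl)acetylide (THF, −78 °C) should give 5-[(tert-butyldimethylsilyl)oxy]-1-(trimethylsilyl)pent-1-yn-3-ol F1. MnO2 in CH2Cl2 should oxidise it to 5-[(tert-butyldimethylsilyl)oxy]-1-(trimethylsilyl)pent-1-yn-3-one F2. Soft enolisation with TMSOTf/Et3N should give tert-butyldimethyl{[(2Z)-5-(trimethylsilyl)-3-[(trimethylsilyl)oxy]pent-2-en-4-yn-1-yl]oxy}silane F3. Inverse-demand Diels–Alder reaction of F3 with 8 (toluene, 80–110 °C) should bond the nucleophilic CH carbon to C2 of 8 and the oxygen-bearing carbon to C4a, giving the bridged lactone cycloadduct of 8 and F3 F4. Loss of CO2 should give 8-{[(tert-butyldimethylsilyl)oxy]methyl}-3-(methoxymethoxy)-7-[(trimethylsilyl)ethynyl]-7-[(trimethylsilyl)oxy]-7,8-dihydro-6H-benzo[c]chromen-6-one F5, and DBU at rt should eliminate trimethylsilanol to give 14.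

Step 9. The sequence may stall after the first addition, because the tetrahedral lithium lactolate can persist until the quench, or because the ketone, flanked by the alkynyl group and the phenoxide-bearing ring, resists a second hard aryllithium. The fallback sets out from 17 and comes back at 23. Addition of 1.2 equiv of 19 at −78 °C with a cold quench should stop at ketone 20, which is then isolated. MOMCl/i-Pr2NEt should cap its phenol to give [3-{[(tert-butyldimethylsilyl)oxy]methyl}-6-[2,4-bis(methoxymethoxy)phenyl]-2-{[4-(methoxymethoxy)phenyl]ethynyl}phenyl][4-(methoxymethoxy)phenyl]methanone F6. The aryl cerium reagent made from 19 and anhydrous CeCl3 (THF, −78 °C), which is less basic and more oxophilic, should add to F6 to give [3-{[(tert-butyldimethylsilyl)oxy]methyl}-6-[2,4-bis(methoxymethoxy)phenyl]-2-{[4-(methoxymethoxy)phenyl]ethynyl}phenyl]bis[4-(methoxymethoxy)phenyl]methanol F7. Under the conditions of step 10, F7 should give 22 and then 23.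

Step 10. The acid needed for MOM cleavage may let the triaryl cation be captured by the neighbouring phenol or the alkyne, or let released formaldehyde condense with the electron-rich rings. The fallback sets out from 17 and comes back at 22, which dehydrates to 23; it moves the acid step to the robust lactone and ends with fluoride. HCl in MeOH/THF on 17 should give 3-hydroxy-8-(hydroxymethyl)-7-[(4-hydroxyphenyl)ethynyl]-6H-benzo[c]chromen-6-one F8. TBSCl/imidazole in DMF should give 3-[(tert-butyldimethylsilyl)oxy]-8-{[(tert-butyldimethylsilyl)oxy]methyl}-7-({4-[(tert-butyldimethylsilyl)oxy]phenyl}ethynyl)-6H-benzo[c]chromen-6-one F9. Commercial (4-bromophenoxy)(tert-butyl)dimethylsilane and n-BuLi should give {4-[(tert-butyldimethylsilyl)oxy]phenyl}lithium F10. An excess of F10 should open F9 to [3-{[(tert-butyldimethylsilyl)oxy]methyl}-6-{4-[(tert-butyldimethylsilyl)oxy]-2-hydroxyphenyl}-2-({4-[(tert-butyldimethylsilyl)oxy]phenyl}ethynyl)phenyl]bis{4-[(tert-butyldimethylsilyl)oxy]phenyl}methanol F11. TBAF buffered with AcOH (THF, 0 °C to rt) should then give 22, which should lose water on mildly acidic work-up to give 23.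

Further compounds
F1 | step 7 | 5-[(tert-butyldimethylsilyl)oxy]-1-(trimethylsilyl)pent-1-yn-3-ol (racemic) | C[Si](C)(C)C#CC(O)CCO[Si](C)(C)C(C)(C)C
F2 | step 7 | 5-[(tert-butyldimethylsilyl)oxy]-1-(trimethylsilyl)pent-1-yn-3-one | C[Si](C)(C)C#CC(=O)CCO[Si](C)(C)C(C)(C)C
F3 | step 7 | tert-butyldimethyl{[(2Z)-5-(trimethylsilyl)-3-[(trimethylsilyl)oxy]pent-2-en-4-yn-1-yl]oxy}silane | C[Si](C)(C)C#C/C(O[Si](C)(C)C)=C/CO[Si](C)(C)C(C)(C)C
F4 | step 7 | bridged lactone cycloadduct of 8 and F3 (racemic, mixture of diastereomers) | COCOc1ccc2c(c1)OC(=O)C13C(=O)OC(C=C23)C(CO[Si](C)(C)C(C)(C)C)C1(O[Si](C)(C)C)C#C[Si](C)(C)C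
F5 | step 7 | 8-{[(tert-butyldimethylsilyl)oxy]methyl}-3-(methoxymethoxy)-7-[(trimethylsilyl)ethynyl]-7-[(trimethylsilyl)oxy]-7,8-dihydro-6H-benzo[c]chromen-6-one (racemic, mixture of diastereomers) | COCOc1ccc2c(c1)OC(=O)C1=C2C=CC(CO[Si](C)(C)C(C)(C)C)C1(O[Si](C)(C)C)C#C[Si](C)(C)C
F6 | step 9 | [3-{[(tert-butyldimethylsilyl)oxy]methyl}-6-[2,4-bis(methoxymethoxy)phenyl]-2-{[4-(methoxymethoxy)phenyl]ethynyl}phenyl][4-(methoxymethoxy)phenyl]methanone | COCOc1ccc(cc1)C(=O)c1c(-c2ccc(OCOC)cc2OCOC)ccc(CO[Si](C)(C)C(C)(C)C)c1C#Cc1ccc(OCOC)cc1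
F7 | step 9 | [3-{[(tert-butyldimethylsilyl)oxy]methyl}-6-[2,4-bis(methoxymethoxy)phenyl]-2-{[4-(methoxymethoxy)phenyl]ethynyl}phenyl]bis[4-(methoxymethoxy)phenyl]methanol | COCOc1ccc(cc1)C(O)(c1ccc(OCOC)cc1)c1c(-c2ccc(OCOC)cc2OCOC)ccc(CO[Si](C)(C)C(C)(C)C)c1C#Cc1ccc(OCOC)cc1
F8 | step 10 | 3-hydroxy-8-(hydroxymethyl)-7-[(4-hydroxyphenyl)ethynyl]-6H-benzo[c]chromen-6-one | Oc1ccc2c(c1)OC(=O)c1c2ccc(CO)c1C#Cc1ccc(O)cc1
F9 | step 10 | 3-[(tert-butyldimethylsilyl)oxy]-8-{[(tert-butyldimethylsilyl)oxy]methyl}-7-({4-[(tert-butyldimethylsilyl)oxy]phenyl}ethynyl)-6H-benzo[c]chromen-6-one | CC(C)(C)[Si](C)(C)Oc1ccc2c(c1)OC(=O)c1c2ccc(CO[Si](C)(C)C(C)(C)C)c1C#Cc1ccc(O[Si](C)(C)C(C)(C)C)cc1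
F10 | step 10 | {4-[(tert-butyldimethylsilyl)oxy]phenyl}lithium | [Li]c1ccc(O[Si](C)(C)C(C)(C)C)cc1
F11 | step 10 | [3-{[(tert-butyldimethylsilyl)oxy]methyl}-6-{4-[(tert-butyldimethylsilyl)oxy]-2-hydroxyphenyl}-2-({4-[(tert-butyldimethylsilyl)oxy]phenyl}ethynyl)phenyl]bis{4-[(tert-butyldimethylsilyl)oxy]phenyl}methanol | CC(C)(C)[Si](C)(C)Oc1ccc(cc1)C(O)(c1ccc(O[Si](C)(C)C(C)(C)C)cc1)c1c(-c2ccc(O[Si](C)(C)C(C)(C)C)cc2O)ccc(CO[Si](C)(C)C(C)(C)C)c1C#Cc1ccc(O[Si](C)(C)C(C)(C)C)cc1
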